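**Plan**

- Core numbering used throughout: C1 (OMe bridgehead), C2 (CHOH), C3 (CHOMe), C4 (CH2), C5 (allyl bridgehead), C6 (CHMe), C7 (CHAr, Ar = 3,4,5-trimethoxyphenyl), C8 (bridging C=O).
- Retrosynthesis: the C2 carbinol and the C3/C4 hydrogens are taken back to a 3-methoxy-3-ene-2,8-dione; C3=C4 is cut (aldol condensation) to a cyclopentanone with a formyl arm on C5 and a methoxyacetyl arm on C1; then C1–C2, C1–OMe, C7–Ar and C5–allyl are cut in turn, back to the Favorskii/ozonolysis keto ester of (S)-pulegone.
- Forward: the five-membered ring C1–C7–C6–C5–C8 is the contracted pulegone ring and is substituted stepwise (allyl, enone, aryl, methoxy, C2–C3 arm); the six-membered ring C1–C2–C3–C4–C5–C8 closes afterwards through the C3–C4 condensation.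
- Enabling feature: the C6 methyl β to C8 is the pulegone methyl, the Favorskii ester carbon is C4, and C2–C3 is a methoxyacetyl unit whose CH2 is the only enolisable carbon and faces a non-enolisable aldehyde held cis on the ring.
- Stereochemistry: C6 from (S)-pulegone; C5, C7 and C1 by 1,2-induction (allylation and aryl addition anti to methyl, aldol anti to aryl); C3 by equilibration to the equatorial methoxy epimer; C2 by equatorial delivery of a bulky hydride.

Key step: step 11

Assumption: metal enolates, aldolates and reagent-derived activated species (alkoxysulfonium ions, copper enolate) are treated as mechanism and carry no number.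
Assumption: stereocentres that a following step erases are left undefined in names and SMILES.

**Route**

Step 1
Reactants: 1 (S)-(−)-pulegone
Product: 3 methyl (2S)-2-methyl-5-(propan-2-ylidene)cyclopentane-1-carboxylate (methyl pulegenate; C1 epimers), via pulegone dibromide 2 (not isolated)
Conditions: Br2, NaHCO3, Et2O, −10 °C; filter; then NaOMe, MeOH, reflux
Reagents that add atoms: sodium methoxide, [Na+].[O-]C
Why: Bromine adds to the exocyclic alkene and methoxide then drives a Favorskii rearrangement (cyclopropanone formation, methoxide opening, loss of the second bromide), which contracts the ring without touching the methyl-bearing centre that becomes C6; the configuration next to the ester does not matter because that carbon is enolised in step 3.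

Step 2
Reactants: 3 methyl pulegenate
Product: 5 methyl (2S)-2-methyl-5-oxocyclopentane-1-carboxylate (C1 epimers), via primary ozonide 4 (not isolated)
Conditions: O3, CH2Cl2, −78 °C; then Me2S, −78 °C → rt
Reagents that add atoms: ozone, [O-][O+]=O
Why: Ozonolysis of the only alkene (cycloaddition to the primary ozonide, cleavage, Me2S reduction) should unmask the C8 ketone as the β-keto ester and release acetone, the ester and the remote stereocentre being inert.

Step 3
Reactants: 5 methyl (2S)-2-methyl-5-oxocyclopentane-1-carboxylate; 6 allyl bromide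
Product: 7 methyl (1S,2S)-1-allyl-2-methyl-5-oxocyclopentane-1-carboxylate (allyl trans to methyl)
Conditions: K2CO3, acetone, reflux
Reagents that add atoms: none
Why: C-Alkylation (SN2) of the stabilised β-keto ester enolate should occur on the ring face anti to the adjacent methyl group, which sets the C5 quaternary centre with allyl trans and the ester carbon (future C4) cis to the methyl.

Step 4
Reactants: 7 methyl (1S,2S)-1-allyl-2-methyl-5-oxocyclopentane-1-carboxylate
Product: 10 methyl (1S,5S)-1-allyl-5-methyl-2-oxocyclopent-3-ene-1-carboxylate, via α-phenylselanyl ketone 8 (not isolated), via selenoxide 9 (not isolated)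
Conditions: LDA (commercial solution), THF, −78 °C; PhSeBr, −78 °C; then 30% H2O2, pyridine, CH2Cl2, 0 °C → rt
Reagents that add atoms: none
Why: Only C1 carries enolisable hydrogens, so enolate selenenylation followed by oxidation and selenoxide syn-elimination should give the C1=C7 enone regiospecifically, the enolate consuming PhSeBr at −78 °C far faster than the terminal alkene could and H2O2/pyridine leaving that alkene untouched.

Step 5
Reactants: 10 methyl (1S,5S)-1-allyl-5-methyl-2-oxocyclopent-3-ene-1-carboxylate; 11 5-bromo-1,2,3-trimethoxybenzene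
Product: 13 methyl (1S,4S,5S)-1-allyl-5-methyl-4-(3,4,5-trimethoxyphenyl)-2-[(trimethylsilyl)oxy]cyclopent-2-ene-1-carboxylate, via arylmagnesium bromide 12 (not isolated)
Conditions: 11, Mg, THF, 40 °C; then CuBr·SMe2 (0.2 equiv), TMSCl, 10, THF, −78 → −40 °C; Et3N, cold aq NaHCO3
Reagents that add atoms: chlorotrimethylsilane, C[Si](C)(C)Cl
Why: TMSCl-accelerated, copper-catalysed conjugate addition of the aryl Grignard reagent should deliver the aryl group to C7 anti to the neighbouring C6 methyl (the trans pattern usual for 4-substituted cyclopentenones) and trap the enolate regiospecifically as the C8=C1 silyl enol ether.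

Step 6
Reactants: 13 silyl enol ether
Product: 15 methyl (1S,2S,3R,4R)-1-allyl-4-hydroxy-2-methyl-5-oxo-3-(3,4,5-trimethoxyphenyl)cyclopentane-1-carboxylate, via α-silyloxy ketone 14 (not isolated)
Conditions: mCPBA (1.05 equiv), NaHCO3, CH2Cl2, −20 °C; then 1 M HCl, THF, 0 °C
Reagents that add atoms: meta-chloroperoxybenzoic acid, OOC(=O)c1cccc(Cl)c1
Why: In this Rubottom oxidation the electron-rich silyl enol ether is epoxidised much faster than the monosubstituted allyl alkene, silyl migration gives the α-silyloxy ketone and dilute acid frees the C1 hydroxyl, expected trans to the aryl group although this centre is flattened again in step 8.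

Step 7
Reactants: 15 α-hydroxy ketone
Product: 16 methyl (1S,2S,3R,4R)-1-allyl-4-methoxy-2-methyl-5-oxo-3-(3,4,5-trimethoxyphenyl)cyclopentane-1-carboxylate
Conditions: MeOTf, 2,6-di-tert-butyl-4-methylpyridine, CH2Cl2, 0 °C → rt
Reagents that add atoms: methyl trifluoromethanesulfonate, COS(=O)(=O)C(F)(F)F
Why: O-Alkylation with methyl triflate and a hindered, non-nucleophilic pyridine base runs under non-enolising conditions, so the α-ketol should be methylated without epimerisation, ketol rearrangement or C-alkylation.

Step 8
Reactants: 16 α-methoxy ketone; 17 methoxyacetaldehyde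
Product: 18 methyl (1S,2S,3R,4R)-1-allyl-4-(1-hydroxy-2-methoxyethyl)-4-methoxy-2-methyl-5-oxo-3-(3,4,5-trimethoxyphenyl)cyclopentane-1-carboxylate (carbinol epimers)
Conditions: LDA, THF, −78 °C; then 17 (freshly distilled), −78 °C; AcOH, −78 °C
Reagents that add atoms: none
Why: C1 holds the only acidic hydrogen, and its lithium enolate should add to the strongly electrophilic α-alkoxy aldehyde (directed aldol addition) on the face anti to the C7 aryl group, which creates the C1 quaternary centre with methoxy cis to aryl and the new two-carbon arm cis to the C5 ester; the carbinol configuration is irrelevant and the cold acidic quench guards against retro-aldol reversal.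

Step 9
Reactants: 18 aldol adduct
Product: 19 2-allyl-2-(hydroxymethyl)-5-(1-hydroxy-2-methoxyethyl)-5-methoxy-3-methyl-4-(3,4,5-trimethoxyphenyl)cyclopentan-1-ol (ring centres C2, C3, C4, C5 as in 18; three carbinol centres uncontrolled)
Conditions: LiAlH4, THF, 0 °C → rt; aq NaOH work-up
Reagents that add atoms: none
Why: LiAlH4 reduction takes the ester to the primary alcohol and the C8 ketone to a carbinol (a lactone formed from the cis hydroxy ester would converge on the same triol), which brings C4 to the alcohol level with no chemoselectivity demand; the new carbinol configurations are erased in step 10.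

Step 10
Reactants: 19 triol
Product: 20 (1R,2S,3R,4S)-1-allyl-4-methoxy-4-(methoxyacetyl)-2-methyl-5-oxo-3-(3,4,5-trimethoxyphenyl)cyclopentane-1-carbaldehyde
Conditions: (COCl)2, DMSO, CH2Cl2, −78 °C; Et3N, −78 → −20 °C; pH 7 buffer
Reagents that add atoms: none
Why: In the Swern oxidation all three hydroxyls are activated as alkoxysulfonium ions before base is added, so no free hydroxyl remains to form a lactol with a new carbonyl group, and the C4 aldehyde, C2 ketone and C8 ketone appear together under non-nucleophilic conditions that the two quaternary 1,3-dicarbonyl centres tolerate.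

Step 11
Reactants: 20 keto aldehyde
Product: 22 (1S,5R,6S,7R)-5-allyl-1,3-dimethoxy-6-methyl-7-(3,4,5-trimethoxyphenyl)bicyclo[3.2.1]oct-3-ene-2,8-dione, via bicyclic aldol 21 (not isolated)
Conditions: dibenzylammonium trifluoroacetate (0.3 equiv), 4 Å MS, toluene, 60 °C
Reagents that add atoms: none
Why: The ammonium salt enolises the methoxyacetyl ketone at C3, its only enolisable position, and activates the formyl group (by protonation or as the iminium ion); C3 adds to C4 to give the β-hydroxy ketone 21 (or its amino counterpart), which loses water (or amine) by E1cB to the conjugated 3-methoxy enone. This is an intramolecular aldol (Knoevenagel-type) condensation of a keto aldehyde, a standard cycloalkenone closure. The six-membered ring C1–C2–C3–C4–C5–C8 closes in the 6-(enolendo)-exo-trig mode, and the new C3=C4 alkene lies inside the three-carbon bridge, so no bridgehead alkene arises. No stereocentre is formed; closure is possible because the two arms are cis on the cyclopentanone, as fixed at C5 in step 3 and at C1 in step 8. The only selectivity needed is chemoselectivity, and it is secured by the substrate (C1 and C5 are quaternary, the aldehyde cannot enolise and is the most electrophilic carbonyl) and by the weakly acidic, poorly nucleophilic medium, which avoids the retro-Claisen cleavage that hydroxide or alkoxide would cause at the two non-enolisable 1,3-dicarbonyl centres.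

Step 12
Reactants: 22 enedione
Product: 24 (1S,3R,5S,6S,7R)-5-allyl-1,3-dimethoxy-6-methyl-7-(3,4,5-trimethoxyphenyl)bicyclo[3.2.1]octane-2,8-dione, via C3-epimeric diketone mixture 23 (not isolated)
Conditions: [(Ph3P)CuH]6 (0.4 equiv), degassed toluene–H2O, rt; filter; then DBU (0.2 equiv), CH2Cl2, rt
Reagents that add atoms: none
Why: Copper hydride from Stryker's reagent adds to C4 of the enone (conjugate reduction) and leaves the isolated allyl alkene and both ketones alone, water protonates the copper enolate at C3, and catalytic DBU then equilibrates C3 through the C2 enolate to the epimer with equatorial methoxy, because an axial C3 substituent would collide with the endo C6 methyl under the two-carbon bridge.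

Step 13
Reactants: 24 saturated diketone
Product: 25 (1R,2R,3R,5S,6S,7R)-5-allyl-2-hydroxy-1,3-dimethoxy-6-methyl-7-(3,4,5-trimethoxyphenyl)bicyclo[3.2.1]octan-8-one (CNP0275320.1)
Conditions: L-Selectride (1.1 equiv), THF, −78 °C; pH 7 buffer, −78 °C → rt
Reagents that add atoms: none
Why: The C8 ketone is shielded by two quaternary neighbours, so the bulky trialkylborohydride should reduce only the C2 ketone and approach it along the equatorial trajectory, on the face turned away from C8, which places the new hydroxyl axial (2R, cis to the C3 methoxy); the cold buffered quench prevents retro-aldol opening of the β-alkoxy ketone.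

**Compound list**

1 | (S)-(−)-pulegone, (5S)-5-methyl-2-(propan-2-ylidene)cyclohexan-1-one | C[C@H]1CCC(=C(C)C)C(=O)C1 | starting material
2 | pulegone dibromide, (5S)-2-bromo-2-(2-bromopropan-2-yl)-5-methylcyclohexan-1-one (C2 epimers) | C[C@H]1CCC(Br)(C(C)(C)Br)C(=O)C1 | intermediate (not isolated)
3 | methyl (2S)-2-methyl-5-(propan-2-ylidene)cyclopentane-1-carboxylate (C1 epimers) | COC(=O)C1[C@@H](C)CCC1=C(C)C | intermediate
4 | primary ozonide of 3 (spiro-1,2,3-trioxolane) | COC(=O)C1[C@@H](C)CCC12OOOC2(C)C | intermediate (not isolated)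
5 | methyl (2S)-2-methyl-5-oxocyclopentane-1-carboxylate (C1 epimers) | COC(=O)C1[C@@H](C)CCC1=O | intermediate
6 | allyl bromide | C=CCBr | starting material
7 | methyl (1S,2S)-1-allyl-2-methyl-5-oxocyclopentane-1-carboxylate | C=CC[C@@]1(C(=O)OC)C(=O)CC[C@@H]1C | intermediate
8 | methyl (1S,2S)-1-allyl-2-methyl-5-oxo-4-(phenylselanyl)cyclopentane-1-carboxylate (C4 epimers) | C=CC[C@@]1(C(=O)OC)C(=O)C([Se]c2ccccc2)C[C@@H]1C | intermediate (not isolated)
9 | selenoxide of 8 | C=CC[C@@]1(C(=O)OC)C(=O)C([Se](=O)c2ccccc2)C[C@@H]1C | intermediate (not isolated)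
10 | methyl (1S,5S)-1-allyl-5-methyl-2-oxocyclopent-3-ene-1-carboxylate | C=CC[C@@]1(C(=O)OC)C(=O)C=C[C@@H]1C | intermediate
11 | 5-bromo-1,2,3-trimethoxybenzene | COc1cc(Br)cc(OC)c1OC | starting material
12 | (3,4,5-trimethoxyphenyl)magnesium bromide | COc1cc([Mg]Br)cc(OC)c1OC | intermediate (not isolated)
13 | methyl (1S,4S,5S)-1-allyl-5-methyl-4-(3,4,5-trimethoxyphenyl)-2-[(trimethylsilyl)oxy]cyclopent-2-ene-1-carboxylate | C=CC[C@@]1(C(=O)OC)C(O[Si](C)(C)C)=C[C@@H](c2cc(OC)c(OC)c(OC)c2)[C@@H]1C | intermediate
14 | methyl (1S,2S,3R,4R)-1-allyl-2-methyl-5-oxo-3-(3,4,5-trimethoxyphenyl)-4-[(trimethylsilyl)oxy]cyclopentane-1-carboxylate | C=CC[C@@]1(C(=O)OC)C(=O)[C@H](O[Si](C)(C)C)[C@@H](c2cc(OC)c(OC)c(OC)c2)[C@@H]1C | intermediate (not isolated)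
15 | methyl (1S,2S,3R,4R)-1-allyl-4-hydroxy-2-methyl-5-oxo-3-(3,4,5-trimethoxyphenyl)cyclopentane-1-carboxylate | C=CC[C@@]1(C(=O)OC)C(=O)[C@H](O)[C@@H](c2cc(OC)c(OC)c(OC)c2)[C@@H]1C | intermediate
16 | methyl (1S,2S,3R,4R)-1-allyl-4-methoxy-2-methyl-5-oxo-3-(3,4,5-trimethoxyphenyl)cyclopentane-1-carboxylate | C=CC[C@@]1(C(=O)OC)C(=O)[C@H](OC)[C@@H](c2cc(OC)c(OC)c(OC)c2)[C@@H]1C | intermediate
17 | methoxyacetaldehyde | COCC=O | starting material
18 | methyl (1S,2S,3R,4R)-1-allyl-4-(1-hydroxy-2-methoxyethyl)-4-methoxy-2-methyl-5-oxo-3-(3,4,5-trimethoxyphenyl)cyclopentane-1-carboxylate (carbinol epimers) | C=CC[C@@]1(C(=O)OC)C(=O)[C@](OC)(C(O)COC)[C@@H](c2cc(OC)c(OC)c(OC)c2)[C@@H]1C | intermediate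
19 | 2-allyl-2-(hydroxymethyl)-5-(1-hydroxy-2-methoxyethyl)-5-methoxy-3-methyl-4-(3,4,5-trimethoxyphenyl)cyclopentan-1-ol (ring centres as in 18; carbinol centres uncontrolled) | C=CC[C@@]1(CO)C(O)[C@](OC)(C(O)COC)[C@@H](c2cc(OC)c(OC)c(OC)c2)[C@@H]1C | intermediate
20 | (1R,2S,3R,4S)-1-allyl-4-methoxy-4-(methoxyacetyl)-2-methyl-5-oxo-3-(3,4,5-trimethoxyphenyl)cyclopentane-1-carbaldehyde | C=CC[C@@]1(C=O)C(=O)[C@](OC)(C(=O)COC)[C@@H](c2cc(OC)c(OC)c(OC)c2)[C@@H]1C | intermediate
21 | 5-allyl-4-hydroxy-1,3-dimethoxy-6-methyl-7-(3,4,5-trimethoxyphenyl)bicyclo[3.2.1]octane-2,8-dione (C3/C4 epimers; other centres as in 22) | C=CC[C@@]12C(O)C(OC)C(=O)[C@@](OC)(C1=O)[C@@H](c1cc(OC)c(OC)c(OC)c1)[C@@H]2C | intermediate (not isolated)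
22 | (1S,5R,6S,7R)-5-allyl-1,3-dimethoxy-6-methyl-7-(3,4,5-trimethoxyphenyl)bicyclo[3.2.1]oct-3-ene-2,8-dione | C=CC[C@@]12C=C(OC)C(=O)[C@@](OC)(C1=O)[C@@H](c1cc(OC)c(OC)c(OC)c1)[C@@H]2C | intermediate
23 | 5-allyl-1,3-dimethoxy-6-methyl-7-(3,4,5-trimethoxyphenyl)bicyclo[3.2.1]octane-2,8-dione, C3 epimer mixture | C=CC[C@@]12CC(OC)C(=O)[C@@](OC)(C1=O)[C@@H](c1cc(OC)c(OC)c(OC)c1)[C@@H]2C | intermediate (not isolated)
24 | (1S,3R,5S,6S,7R)-5-allyl-1,3-dimethoxy-6-methyl-7-(3,4,5-trimethoxyphenyl)bicyclo[3.2.1]octane-2,8-dione | C=CC[C@@]12C[C@@H](OC)C(=O)[C@@](OC)(C1=O)[C@@H](c1cc(OC)c(OC)c(OC)c1)[C@@H]2C | intermediate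
25 | (1R,2R,3R,5S,6S,7R)-5-allyl-2-hydroxy-1,3-dimethoxy-6-methyl-7-(3,4,5-trimethoxyphenyl)bicyclo[3.2.1]octan-8-one | C=CC[C@@]12C[C@@H](OC)[C@@H](O)[C@@](OC)(C1=O)[C@@H](c1cc(OC)c(OC)c(OC)c1)[C@@H]2C | target

**Summary**

Total step count: 13. Longest linear sequence: 13 steps, from 1 to 25; compounds 6, 11 and 17 are purchased.

Steps most likely to fail:

1. Step 8. The addition of the hindered, fully substituted enolate may reverse (retro-aldol), the enolate may simply deprotonate the enolisable aldehyde, or facial control at C1 may be incomplete. The fallback sets out from 16. LDA and TMSCl (THF, −78 °C) should convert it into its silyl enol ether, methyl 1-allyl-3-methoxy-5-methyl-4-(3,4,5-trimethoxyphenyl)-2-[(trimethylsilyl)oxy]cyclopent-2-ene-1-carboxylate F1. This is added to 17 with BF3·OEt2 in CH2Cl2 at −78 °C (Mukaiyama aldol addition). The Lewis-acid addition involves no basic enolate, does not reverse under the conditions and should again occur anti to the aryl group. Aqueous work-up brings the route back at 18.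

2. Step 11. Nucleophilic cleavage at the quaternary 1,3-dicarbonyl centres (retro-Claisen deformylation or deacylation by the amine) may compete with ring closure, or the reaction may stall before dehydration. The fallback sets out from 20. TMSOTf/Et3N (CH2Cl2, −78 °C) should silylate the only enolisable ketone to give the silyl enol ether 1-allyl-4-methoxy-4-[2-methoxy-1-(trimethylsilyloxy)ethenyl]-2-methyl-5-oxo-3-(3,4,5-trimethoxyphenyl)cyclopentane-1-carbaldehyde F2. BF3·OEt2 at −78 °C then closes the ring by intramolecular Mukaiyama aldol addition to the aldol 21, which is isolated this time. Mesylation (MsCl, Et3N, 0 °C) gives 5-allyl-1,3-dimethoxy-6-methyl-2,8-dioxo-7-(3,4,5-trimethoxyphenyl)bicyclo[3.2.1]octan-4-yl methanesulfonate F3, and DBU-induced E1cB elimination brings the route back at 22. The tricarbonyl compound meets no nucleophilic amine or protic base in this sequence.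

3. Step 13. Hydride may be delivered from the C8 face (axial attack), giving the equatorial C2 alcohol, since both faces of the C2 carbonyl carry one close hydrogen and the intrinsic bias is uncertain. The fallback sets out from 24 and comes back at 25. It replaces substrate control by reagent control: CBS reduction with (S)-2-methyl-CBS-oxazaborolidine and catecholborane in toluene at −78 °C. The catalyst distinguishes the quaternary C1 side (large) from the C3 methine side (small) and, in the (S) series, should deliver hydride to the face that gives the (2R)-alcohol. Catecholborane does not hydroborate the allyl group at this temperature, and the C8 ketone is too hindered to bind the catalyst. This fallback passes through no new compound (F0).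

Further compounds
F1 | step 8 | methyl 1-allyl-3-methoxy-5-methyl-4-(3,4,5-trimethoxyphenyl)-2-[(trimethylsilyl)oxy]cyclopent-2-ene-1-carboxylate (silyl enol ether of 16) | C=CC[C@@]1(C(=O)OC)C(O[Si](C)(C)C)=C(OC)[C@@H](c2cc(OC)c(OC)c(OC)c2)[C@@H]1C
F2 | step 11 | 1-allyl-4-methoxy-4-[2-methoxy-1-(trimethylsilyloxy)ethenyl]-2-methyl-5-oxo-3-(3,4,5-trimethoxyphenyl)cyclopentane-1-carbaldehyde (silyl enol ether of 20) | C=CC[C@@]1(C=O)C(=O)[C@](OC)(C(O[Si](C)(C)C)=COC)[C@@H](c2cc(OC)c(OC)c(OC)c2)[C@@H]1C
F3 | step 11 | 5-allyl-1,3-dimethoxy-6-methyl-2,8-dioxo-7-(3,4,5-trimethoxyphenyl)bicyclo[3.2.1]octan-4-yl methanesulfonate | C=CC[C@@]12C(OS(C)(=O)=O)C(OC)C(=O)[C@@](OC)(C1=O)[C@@H](c1cc(OC)c(OC)c(OC)c1)[C@@H]2C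
F0 | step 13 | none | none
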